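**Retrosynthetic overview**
1. Numbering (phthalide type). The unprimed unit is the butenolide (C1, O2, C3, C3a, C7a) fused to ring A (C3a, C4, C5, C6, C7, C7a). The primed unit is lactone B and ring B, which share the bond C3a'–C7a' with the cyclobutane (C6, C7, C3a', C7a').
2. Enabling feature. The only alkene of ring A, C3a=C7a, is also the butenolide alkene: C7a is alpha to C1=O and C3a sits next to the enol-ether carbon C3. The bond C5–C6 lies opposite that alkene in ring A, so C5 is the delta carbon of a dienoate C1(=O)–C7a=C3a–C4=C5, and C6 is a cyclobutane CH.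
3. Key disconnection. C3a=C7a comes from an intramolecular Horner–Wadsworth–Emmons olefination of a phosphonoacetate enol ester of oct-1-ene-3,4-dione. C5–C6 comes from 6-endo addition of a C6 radical to the vinyl group. Both happen in one domino, and the extra carboxyl group on C6 is a traceless activator that leaves as CO2.
4. The cyclobutane comes from an enone–alkynoate [2+2] photocycloaddition. C7 is set by hydride delivery to an alkylidene phosphonoacetate. Lactone B is built by E-selective iodolactonisation and Negishi coupling.
5. Ring order: ring B (bought), then the cyclobutene, then lactone B, then the butenolide and ring A together.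

Key step: step 19

Remark: the SMILES is read literally. The butylidene of the conjugated unit is Z. That of lactone B is E (propyl cis to C3a').

**Step 1**
Reactants: 1 3-ethoxycyclohex-2-en-1-one; 2 ethynyl(trimethyl)silane
Product: 4 3-[(trimethylsilyl)ethynyl]cyclohex-2-en-1-one, via propargylic alcohol 3 (not isolated)
Conditions: 2, n-BuLi, THF, −78 °C; 1; then 1 M HCl, 23 °C
Reagents that add atoms: none
Why: 1,2-Addition of the lithium acetylide to the vinylogous ester, then acid hydrolysis with loss of ethanol (Stork–Danheiser transposition), moves the carbonyl and gives the 3-alkynyl enone; no stereocentre is formed.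

**Step 2**
Reactants: 4 3-[(trimethylsilyl)ethynyl]cyclohex-2-en-1-one
Product: 5 2-iodo-3-[(trimethylsilyl)ethynyl]cyclohex-2-en-1-one
Conditions: I2, pyridine–CH2Cl2 1:1, 23 °C
Reagents that add atoms: iodine II
Why: Pyridine-mediated alpha-iodination of an enone (conjugate addition of pyridine, iodination of the enolate, elimination of pyridine) puts the halogen on the carbon that becomes C7a'.

**Step 3**
Reactants: 5 2-iodo-3-[(trimethylsilyl)ethynyl]cyclohex-2-en-1-one; 6 2-(trimethylsilyl)ethanol
Product: 7 2-(trimethylsilyl)ethyl 6-oxo-2-[(trimethylsilyl)ethynyl]cyclohex-1-ene-1-carboxylate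
Conditions: PdCl2(PPh3)2 (5 mol %), CO (1 atm), 6, Et3N, DMF, 60 °C
Reagents that add atoms: carbon monoxide [C-]#[O+]
Why: Palladium-catalysed alkoxycarbonylation of the alkenyl iodide (oxidative addition to zerovalent palladium, CO insertion, alcoholysis) installs C1' as a fluoride-labile ester and leaves the silyl alkyne untouched.

**Step 4**
Reactants: 8 propiolic acid; 6 2-(trimethylsilyl)ethanol
Product: 9 2-(trimethylsilyl)ethyl propiolate
Conditions: DCC, DMAP (cat.), CH2Cl2, −20 to 0 °C
Reagents that add atoms: none
Why: Steglich esterification at low temperature is the usual way to esterify propiolic acid without conjugate addition.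

**Step 5**
Reactants: 7 2-(trimethylsilyl)ethyl 6-oxo-2-[(trimethylsilyl)ethynyl]cyclohex-1-ene-1-carboxylate; 9 2-(trimethylsilyl)ethyl propiolate
Product: 10 racemic cis-fused bis[2-(trimethylsilyl)ethyl] 2-oxo-6-[(trimethylsilyl)ethynyl]bicyclo[4.2.0]oct-7-ene-1,8-dicarboxylate (ester on C6, H on C7, alkynyl on C3a', ester on C7a')
Conditions: hν (366 nm), 9 (10 equiv), CH2Cl2, −20 °C
Reagents that add atoms: none
Why: Enone–alkyne [2+2] photocycloaddition through the enone triplet: the acceptor-bearing alkyne carbon bonds to the enone alpha carbon (head-to-head rule for electron-poor partners), and the cyclobutene can only be cis-fused, which fixes the relative configuration of the quaternary centres C3a' and C7a'.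

**Step 6**
Reactants: 10 racemic cyclobutene keto diester
Product: 11 (7'R)-alcohol, single enantiomer with the C3a'/C7a' configuration of the target (the 2-hydroxy analogue of 10)
Conditions: (S)-2-methyl-CBS-oxazaborolidine (0.5 equiv), catecholborane, toluene, −78 to −40 °C; aqueous work-up; separation on SiO2
Reagents that add atoms: none
Why: Corey–Bakshi–Shibata reduction under reagent control (quaternary C7a' as the large group, C6'H2 as the small group) gives the 7'R carbinol from both enantiomers of 10, so the racemate becomes two separable diastereomers and taking 11 fixes the absolute configuration of C3a' and C7a'.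

**Step 7**
Reactants: 11 (7'R)-alcohol
Product: 12 bis[2-(trimethylsilyl)ethyl] 6-[(trimethylsilyl)ethynyl]bicyclo[4.2.0]octa-2,7-diene-1,8-dicarboxylate (C6'=C7' alkene in ring B)
Conditions: Burgess reagent, toluene, 70 °C
Reagents that add atoms: none
Why: Burgess dehydration (syn elimination of the sulfamate) can only run towards C6' because C7a' is quaternary, and its concerted course avoids a cyclobutylcarbinyl cation; the carbinol stereocentre is erased.

**Step 8**
Reactants: 12 cyclobutene diene diester; 13 tert-butyl (diethoxyphosphoryl)acetate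
Product: 16 alkylidene phosphonoacetate (C7=C7a, bearing P(O)(OEt)2 and CO2t-Bu on C7a; alkene geometry and C6 not defined), via Michael adduct 14 (not isolated), via iodide 15 (not isolated)
Conditions: 13, NaH, THF, 0 °C; 12, 0 to 23 °C; I2, −78 °C; DBU, 23 °C
Reagents that add atoms: none
Why: Michael addition of the phosphonoacetate anion to the strained cyclobutene ester, iodination of the resulting phosphonate carbanion and E2 dehydroiodination join C7 to C7a and deliberately return C7 to sp2, because carbon enters from the open alkynyl face, which is the wrong face.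

**Step 9**
Reactants: 16 alkylidene phosphonoacetate
Product: 17 saturated phosphonoacetate (H7 on the alkynyl face, phosphonoacetate arm on the ring B face; epimers at C6 and C7a)
Conditions: NaBH4, THF–EtOH, −20 °C; AcOH
Reagents that add atoms: none
Why: Conjugate borohydride reduction of the alkylidene phosphonoacetate: hydride reaches C7 from the face of the slim alkynyl group, away from the C4' methylene of ring B, so H7 ends on the future lactone B face and the arm on the ring B face.

**Step 10**
Reactants: 17 saturated phosphonoacetate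
Product: 18 alkynyl diacid (terminal alkyne on C3a', CO2H on C7a' and on C6, tert-butyl ester kept)
Conditions: TBAF (6 equiv), THF, 0 to 23 °C; 1 M HCl
Reagents that add atoms: none
Why: Fluoride-induced fragmentation of both 2-(trimethylsilyl)ethyl esters and protodesilylation of the alkyne occur in one operation; the tert-butyl ester and the phosphonate are inert to fluoride.

**Step 11**
Reactants: 18 alkynyl diacid
Product: 19 (E)-iodomethylene lactone B acid (lactone C1'–O2'–C3', iodine cis to C3a', free CO2H on C6)
Conditions: NIS, NaHCO3, MeCN, 0 °C, dark; 1 M HCl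
Reagents that add atoms: N-iodosuccinimide O=C1CCC(=O)N1I
Why: Iodolactonisation of a 4-alkynoic acid: 5-exo-dig anti addition of the C1' carboxylate and iodine across the alkyne gives only the E iodoalkylidene lactone, whereas the C6 acid could only form a strained bridged lactone and the ring B alkene only a 5-endo or 4-exo product.

**Step 12**
Reactants: 19 (E)-iodomethylene lactone B acid
Product: 20 (E)-butylidene lactone B acid (propyl cis to C3a')
Conditions: n-PrZnBr (3 equiv), PdCl2(dppf) (5 mol %), THF, 23 °C; 1 M HCl
Reagents that add atoms: n-propylzinc bromide CCC[Zn]Br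
Why: Negishi coupling of the alkenyl iodide: oxidative addition to zerovalent palladium and reductive elimination keep the alkene geometry, so propyl replaces iodine cis to C3a' (E), and dppf suppresses beta-hydride elimination.

**Step 13**
Reactants: 20 (E)-butylidene lactone B acid
Product: 21 N-acyloxyphthalimide of the C6 acid
Conditions: N-hydroxyphthalimide, DIC, DMAP (cat.), CH2Cl2, 23 °C
Reagents that add atoms: N-hydroxyphthalimide ON1C(=O)c2ccccc2C1=O
Why: Carbodiimide esterification turns the C6 carboxyl group into the redox-active ester that later leaves as CO2.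

**Step 14**
Reactants: 21 N-acyloxyphthalimide tert-butyl ester
Product: 22 phosphonoacetic acid (free C1 acid)
Conditions: TFA–CH2Cl2 1:3, 0 to 23 °C
Reagents that add atoms: none
Why: Acidolysis of the tert-butyl ester (loss of isobutene) frees the C1 acid; the N-acyloxyphthalimide, the phosphonate and the enol lactone tolerate anhydrous trifluoroacetic acid for the short time needed.

**Step 15**
Reactants: 23 N,N'-dimethoxy-N,N'-dimethyloxamide
Product: 24 N-methoxy-N-methyl-2-oxohexanamide
Conditions: n-BuMgCl (1.0 equiv), THF, −78 to 0 °C; 1 M HCl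
Reagents that add atoms: n-butylmagnesium chloride CCCC[Mg]Cl
Why: Weinreb ketone synthesis: one equivalent of Grignard reagent adds once to the bis-Weinreb oxamide because the chelated tetrahedral intermediate survives until the quench.

**Step 16**
Reactants: 24 N-methoxy-N-methyl-2-oxohexanamide
Product: 25 (Z)-2-[(tert-butyldimethylsilyl)oxy]-N-methoxy-N-methylhex-2-enamide
Conditions: TBSOTf, Et3N, CH2Cl2, 0 °C
Reagents that add atoms: tert-butyldimethylsilyl triflate CC(C)(C)[Si](C)(C)OS(=O)(=O)C(F)(F)F
Why: Soft enolisation and O-silylation of the alpha-keto amide: only C8 carries enolisable hydrogen, and the Z silyl enol ether (propyl cis to oxygen, trans to the amide carbonyl) is favoured by allylic strain, which sets the Z geometry of C3=C8.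

**Step 17**
Reactants: 25 (Z)-silyl enol ether Weinreb amide
Product: 26 (Z)-4-[(tert-butyldimethylsilyl)oxy]octa-1,4-dien-3-one
Conditions: vinylMgBr, THF, −78 to −20 °C; inverse quench into cold 1 M HCl
Reagents that add atoms: vinylmagnesium bromide C=C[Mg]Br
Why: Weinreb ketone synthesis with vinylmagnesium bromide; the acidic inverse quench keeps the liberated hydroxylamine from adding to the vinyl ketone.

**Step 18**
Reactants: 22 phosphonoacetic acid; 26 (Z)-4-[(tert-butyldimethylsilyl)oxy]octa-1,4-dien-3-one
Product: 28 (Z)-enol ester (C1(=O)–O2–C3(=C8H–Pr)–C3a(=O)–C4H=C5H2, phosphonate on C7a, N-acyloxyphthalimide on C6), via acid fluoride 27 (not isolated)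
Conditions: cyanuric fluoride, pyridine, CH2Cl2, −20 °C; then 26, TBAT (5 mol %), THF, −40 °C
Reagents that add atoms: none
Why: Acid fluoride formation and fluoride-catalysed O-acylation of the silyl enol ether (naked enolate, hard acyl donor, Si–F bond as driving force) give the enol ester with retention of the Z geometry; the hindered N-acyloxyphthalimide is far less electrophilic than the acid fluoride.

**Step 19**
Reactants: 28 (Z)-enol ester
Product: 30 target (3Z,3'E,6S,7R,3a'S,7a'R)-dimer CNP0371639.1, via vinyl butenolide 29 (not isolated)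
Conditions: Ru(bpy)3(PF6)2 (2 mol %), Hantzsch ester (1.5 equiv), i-Pr2NEt (4 equiv), LiCl (5 equiv), MeCN (2 mM), 23 °C, 30 min dark, then 450 nm LED
Reagents that add atoms: none
Why: Proposed new method: LiCl/i-Pr2NEt deprotonates C7a–H of 28 and the carbanion closes on the C3a ketone (5-exo-trig, then loss of diethyl phosphate) to give the 4-vinyl-5-butylidene butenolide 29, whose new dienoate makes C5 a radical acceptor within ring-closing reach of C6; the same amine then quenches excited Ru(bpy)3(PF6)2, the reduced complex fragments the N-acyloxyphthalimide (loss of CO2 and phthalimide anion), and the C6 cyclobutyl radical adds to C5 (6-endo-trig) before the delocalised C4/C7a radical takes a hydrogen atom from the Hantzsch ester. The closest known reaction types are the Masamune–Roush intramolecular Horner–Wadsworth–Emmons synthesis of butenolides from alpha-acyloxy ketones and the reductive decarboxylative Giese reaction of N-acyloxyphthalimides with butenolide and dienoate acceptors; only their merger under one reagent set that shares the amine is new. The one new stereocentre, C6, is controlled by C7: the radical is planar and the link C7–C7a=C3a–C4 can bring C5 only to the face that bears C7a, because a trans-fused bicyclo[4.2.0]octene is out of reach, so H6 ends cis to H7. The order of events is secured by ring size (before olefination the radical could only close a nine-membered ring) and by the dark period, and 6-endo beats 5-exo because attack at C4 would give a primary radical in a strained bicyclo[3.2.0] frame whereas attack at C5 gives a carbonyl-stabilised allyl radical. Hydrogen delivery at C7a instead of C4 is corrected by the amine base, which moves the alkene into the tetrasubstituted, fully conjugated C3a=C7a position. The low triplet energy of the ruthenium sensitiser and the absence of acid protect the Z alkene of the new butenolide and the E alkene of lactone B.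

**Compound list**
1 | 3-ethoxycyclohex-2-en-1-one | CCOC1=CC(=O)CCC1 | starting material
2 | ethynyl(trimethyl)silane | C#C[Si](C)(C)C | starting material
3 | 3-ethoxy-1-[(trimethylsilyl)ethynyl]cyclohex-2-en-1-ol (racemic) | CCOC1=CC(O)(C#C[Si](C)(C)C)CCC1 | intermediate
4 | 3-[(trimethylsilyl)ethynyl]cyclohex-2-en-1-one | O=C1C=C(C#C[Si](C)(C)C)CCC1 | intermediate
5 | 2-iodo-3-[(trimethylsilyl)ethynyl]cyclohex-2-en-1-one | O=C1C(I)=C(C#C[Si](C)(C)C)CCC1 | intermediate
6 | 2-(trimethylsilyl)ethanol | C[Si](C)(C)CCO | starting material
7 | 2-(trimethylsilyl)ethyl 6-oxo-2-[(trimethylsilyl)ethynyl]cyclohex-1-ene-1-carboxylate | O=C1CCCC(C#C[Si](C)(C)C)=C1C(=O)OCC[Si](C)(C)C | intermediate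
8 | propiolic acid | C#CC(=O)O | starting material
9 | 2-(trimethylsilyl)ethyl propiolate | C#CC(=O)OCC[Si](C)(C)C | intermediate
10 | cyclobutene keto diester (racemic; the enantiomer carried on is drawn) | O=C1CCC[C@]2(C#C[Si](C)(C)C)C=C(C(=O)OCC[Si](C)(C)C)[C@]12C(=O)OCC[Si](C)(C)C | intermediate
11 | (7'R)-alcohol | O[C@@H]1CCC[C@]2(C#C[Si](C)(C)C)C=C(C(=O)OCC[Si](C)(C)C)[C@]12C(=O)OCC[Si](C)(C)C | intermediate
12 | cyclobutene diene diester | C[Si](C)(C)C#C[C@]12CCC=C[C@@]1(C(=O)OCC[Si](C)(C)C)C(C(=O)OCC[Si](C)(C)C)=C2 | intermediate
13 | tert-butyl (diethoxyphosphoryl)acetate | CCOP(=O)(CC(=O)OC(C)(C)C)OCC | starting material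
14 | Michael adduct (new centres not defined) | C[Si](C)(C)C#C[C@]12CCC=C[C@@]1(C(=O)OCC[Si](C)(C)C)C(C(=O)OCC[Si](C)(C)C)C2C(C(=O)OC(C)(C)C)P(=O)(OCC)OCC | intermediate
15 | alpha-iodo phosphonoacetate (new centres not defined) | C[Si](C)(C)C#C[C@]12CCC=C[C@@]1(C(=O)OCC[Si](C)(C)C)C(C(=O)OCC[Si](C)(C)C)C2C(I)(C(=O)OC(C)(C)C)P(=O)(OCC)OCC | intermediate
16 | alkylidene phosphonoacetate (alkene geometry and C6 not defined) | C[Si](C)(C)C#C[C@]12CCC=C[C@@]1(C(=O)OCC[Si](C)(C)C)C(C(=O)OCC[Si](C)(C)C)C2=C(C(=O)OC(C)(C)C)P(=O)(OCC)OCC | intermediate
17 | saturated phosphonoacetate (C6 and C7a epimers) | C[Si](C)(C)C#C[C@]12CCC=C[C@@]1(C(=O)OCC[Si](C)(C)C)C(C(=O)OCC[Si](C)(C)C)[C@H]2C(C(=O)OC(C)(C)C)P(=O)(OCC)OCC | intermediate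
18 | alkynyl diacid (C6 and C7a epimers) | C#C[C@]12CCC=C[C@@]1(C(=O)O)C(C(=O)O)[C@H]2C(C(=O)OC(C)(C)C)P(=O)(OCC)OCC | intermediate
19 | (E)-iodomethylene lactone B acid | OC(=O)C1[C@@H](C(C(=O)OC(C)(C)C)P(=O)(OCC)OCC)[C@@]23CCC=C[C@@]12C(=O)O/C3=C/I | intermediate
20 | (E)-butylidene lactone B acid | OC(=O)C1[C@@H](C(C(=O)OC(C)(C)C)P(=O)(OCC)OCC)[C@@]23CCC=C[C@@]12C(=O)O/C3=C/CCC | intermediate
21 | N-acyloxyphthalimide tert-butyl ester | O=C(ON1C(=O)c2ccccc2C1=O)C1[C@@H](C(C(=O)OC(C)(C)C)P(=O)(OCC)OCC)[C@@]23CCC=C[C@@]12C(=O)O/C3=C/CCC | intermediate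
22 | phosphonoacetic acid | O=C(ON1C(=O)c2ccccc2C1=O)C1[C@@H](C(C(=O)O)P(=O)(OCC)OCC)[C@@]23CCC=C[C@@]12C(=O)O/C3=C/CCC | intermediate
23 | N,N'-dimethoxy-N,N'-dimethyloxamide | CON(C)C(=O)C(=O)N(C)OC | starting material
24 | N-methoxy-N-methyl-2-oxohexanamide | CCCCC(=O)C(=O)N(C)OC | intermediate
25 | (Z)-2-[(tert-butyldimethylsilyl)oxy]-N-methoxy-N-methylhex-2-enamide | CCC/C=C(\O[Si](C)(C)C(C)(C)C)C(=O)N(C)OC | intermediate
26 | (Z)-4-[(tert-butyldimethylsilyl)oxy]octa-1,4-dien-3-one | CCC/C=C(\O[Si](C)(C)C(C)(C)C)C(=O)C=C | intermediate
27 | acid fluoride | O=C(ON1C(=O)c2ccccc2C1=O)C1[C@@H](C(C(=O)F)P(=O)(OCC)OCC)[C@@]23CCC=C[C@@]12C(=O)O/C3=C/CCC | intermediate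
28 | (Z)-enol ester, precursor of the key step | O=C(ON1C(=O)c2ccccc2C1=O)C1[C@@H](C(C(=O)O/C(=C\CCC)C(=O)C=C)P(=O)(OCC)OCC)[C@@]23CCC=C[C@@]12C(=O)O/C3=C/CCC | intermediate
29 | vinyl butenolide | O=C(ON1C(=O)c2ccccc2C1=O)C1[C@@H](C2=C(C=C)/C(=C/CCC)OC2=O)[C@@]23CCC=C[C@@]12C(=O)O/C3=C/CCC | intermediate
30 | CNP0371639.1 | CCC/C=C1\OC(=O)C2=C1CC[C@H]1[C@@H]2[C@@]23CCC=C[C@@]12C(=O)O/C3=C/CCC | target

**Count**
Total steps: 19. Longest linear sequence: 15 (steps 1–3, 5–14, 18, 19).

**Steps most likely to fail**

Step 19. The redox-active ester may fragment before the olefination is complete, or the butylidene groups may isomerise under light. The fallback sets out from 28. The olefination is run alone (LiCl, DBU, MeCN, dark) and 29 is isolated. Ring A is then closed without light by the nickel-catalysed, zinc-driven decarboxylative Giese reaction (Ni(ClO4)2·6H2O, Zn, LiCl, MeCN). The route is rejoined at 30.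

Step 5. The enone triplet may add slowly to the electron-poor alkyne, or in the wrong orientation. The fallback sets out from 7. An alkene takes the place of the alkyne: photocycloaddition with 2-(trimethylsilyl)ethyl 2-chloroacrylate, a faster captodative partner with the same head-to-head bias, should give the chlorocyclobutane F1. Dehydrochlorination with DBU then installs the cyclobutene. The route is rejoined at 10.

Step 18. C-acylation of the enolate may compete with O-acylation, or fluoride or enolate base may trigger olefination early. The fallback sets out from 22 and 26 and replaces enolate acylation by O–H addition to a ketene under nearly neutral conditions.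
- 22 is converted with 1-chloro-N,N,2-trimethylpropenylamine into the acid chloride F2.
- Et3N eliminates HCl from F2 to give the phosphonoketene F3.
- F3 is trapped by the enol form of oct-1-ene-3,4-dione F4, freed from 26 with HF·pyridine just before use.

The route is rejoined at 28.

**Further compounds**
F0 | step 19 | none | none
F1 | step 5 | chlorocyclobutane (racemic, chloride and ester on C6) | O=C1CCC[C@]2(C#C[Si](C)(C)C)CC(Cl)(C(=O)OCC[Si](C)(C)C)[C@]12C(=O)OCC[Si](C)(C)C
F2 | step 18 | acid chloride of 22 | O=C(ON1C(=O)c2ccccc2C1=O)C1[C@@H](C(C(=O)Cl)P(=O)(OCC)OCC)[C@@]23CCC=C[C@@]12C(=O)O/C3=C/CCC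
F3 | step 18 | phosphonoketene | O=C(ON1C(=O)c2ccccc2C1=O)C1[C@@H](C(=C=O)P(=O)(OCC)OCC)[C@@]23CCC=C[C@@]12C(=O)O/C3=C/CCC
F4 | step 18 | oct-1-ene-3,4-dione | CCCCC(=O)C(=O)C=C
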